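**Plan**
- Last cuts: the two ring A O–CH3 bonds and the C5'–Br bond of ring B.
- Central cut: ring B has oxygen on C2', C4' and C6', so it is the aromatic tautomer of a cyclohexane-1,3,5-trione. It is opened at C2'–C3' and C5'–C6' into a benzylmalonate (C2'–C1'–C6', with the CH2 already on C1') and diethyl 3-oxopentanedioate (C3'–C4'–C5'); the two ester groups of the latter end up on C3' and C5'.
- The CH2–C1' bond is cut next, back to a ring A aldehyde and diethyl malonate (Knoevenagel condensation, then conjugate reduction). Ring A comes from 5-bromovanillin by bromination and O-methylation.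
- Forward: ring A is bought and decorated, the malonate chain is attached, ring B is closed in one base-mediated step, then decarboxylated, monobrominated and demethylated.
- Stereochemistry: the target has no stereocentre, so nothing has to be controlled.

Key step: step 5

Remark on the chemistry: 5-bromovanillin is taken as a commercial starting material. Locants follow the target: ring A has C1 (CH2), C2/C3 (Br), C4/C5 (O), C6 (H); ring B has C1' (CH2), C2'/C4'/C6' (O), C3' (H), C5' (Br).

Step 1
Reactants: 1 5-bromovanillin (3-bromo-4-hydroxy-5-methoxybenzaldehyde)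
Product: 2 2,3-dibromo-4-hydroxy-5-methoxybenzaldehyde
Conditions: Br2 (1.1 equiv), Fe powder (cat.), AcOH, rt
Reagents that add atoms: bromine, BrBr
Why: Electrophilic aromatic bromination, in which the positions ortho and para to the phenol are already filled, so the methoxy group should direct bromine to its free para position next to the aldehyde, the other open carbon being only ortho-activated and wedged between CHO and OMe.

Step 2
Reactants: 2 2,3-dibromo-4-hydroxy-5-methoxybenzaldehyde
Product: 3 2,3-dibromo-4,5-dimethoxybenzaldehyde
Conditions: MeI, K2CO3, DMF, rt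
Reagents that add atoms: iodomethane, CI
Why: Williamson ether synthesis, in which the acidic phenoxide is alkylated on oxygen, and the methyl ether keeps ring A inert to the alkoxide, hydride and hydroxide used later.

Step 3
Reactants: 3 2,3-dibromo-4,5-dimethoxybenzaldehyde; 4 diethyl malonate
Product: 5 diethyl 2-[(2,3-dibromo-4,5-dimethoxyphenyl)methylidene]malonate
Conditions: piperidine (cat.), AcOH (cat.), toluene, reflux, Dean–Stark
Reagents that add atoms: none
Why: Knoevenagel condensation driven by azeotropic removal of water, which joins the benzylic carbon to the future C1' and, unlike alkylation with a benzyl halide, cannot give a dialkylated malonate.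

Step 4
Reactants: 5 diethyl 2-[(2,3-dibromo-4,5-dimethoxyphenyl)methylidene]malonate
Product: 6 diethyl 2-[(2,3-dibromo-4,5-dimethoxyphenyl)methyl]malonate
Conditions: NaBH4, EtOH, 0 °C; then aq. HCl
Reagents that add atoms: none
Why: Conjugate hydride reduction of a doubly activated Michael acceptor, in which hydride adds at the benzylic carbon and the resulting malonate enolate shields the esters from further reduction, while aryl bromides and aryl ethers do not react with NaBH4.

Step 5
Reactants: 6 diethyl 2-[(2,3-dibromo-4,5-dimethoxyphenyl)methyl]malonate; 7 diethyl 3-oxopentanedioate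
Product: 9 diethyl 5-[(2,3-dibromo-4,5-dimethoxyphenyl)methyl]-2,4,6-trihydroxyisophthalate, via open-chain dioxoheptanedioate triester 8 (not isolated)
Conditions: NaOEt (2.5 equiv), EtOH, reflux, slow addition of 7 (1.5 equiv); EtOH distilled off, 120 °C; then aq. HCl
Reagents that add atoms: none
Why: The more acidic oxoglutarate 7 is deprotonated first and its enolate carbon acylates one ester carbonyl of malonate 6 in an intermolecular Claisen condensation (C2'–C3', giving 8), after which the second activated methylene of 8 attacks the remaining malonate ester in a 6-exo-trig Dieckmann closure (C5'–C6') that completes ring B. The cyclohexane-1,3,5-trione so formed carries a hydrogen on every carbon between its carbonyls, C1' included, so it should tautomerise fully to the aromatic triol, and deprotonation of this acidic, chelated phloroglucinol diester by the excess alkoxide pulls the sequence to completion. The closest known reaction type is the sodium alkoxide condensation of malonic esters with 3-oxoglutaric esters to 2,4,6-trihydroxyisophthalates, a double Claisen (3+3) annulation. No stereocentre is formed. The step needs ring closure at carbon instead of enol oxygen and cross-condensation instead of self-condensation of 7: all acylations are reversible under ethoxide, so a pyranone or a non-enolisable C-acylated malonate should reopen while only the aromatic product is withdrawn as its salt, and slow addition of an excess of 7 keeps its self-condensation down. The aryl bromides and methyl ethers of ring A are inert to NaOEt under these conditions, and the two ester groups left on C3' and C5' keep ring B blocked until the next step.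

Step 6
Reactants: 9 diethyl 5-[(2,3-dibromo-4,5-dimethoxyphenyl)methyl]-2,4,6-trihydroxyisophthalate
Product: 11 2-[(2,3-dibromo-4,5-dimethoxyphenyl)methyl]benzene-1,3,5-triol, via trihydroxyisophthalic diacid 10 (not isolated)
Conditions: KOH, H2O/EtOH (degassed), reflux, N2; then HCl to pH 1, 60 °C
Reagents that add atoms: none
Why: Ester saponification followed by protodecarboxylation, which is easy for 2,4,6-trihydroxybenzoic acids because ring protonation at the carboxyl-bearing carbon gives a β-keto acid tautomer that loses CO2 on gentle warming, while the ring A bromides and methyl ethers tolerate aqueous hydroxide.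

Step 7
Reactants: 11 2-[(2,3-dibromo-4,5-dimethoxyphenyl)methyl]benzene-1,3,5-triol
Product: 12 2-bromo-4-[(2,3-dibromo-4,5-dimethoxyphenyl)methyl]benzene-1,3,5-triol
Conditions: NBS (1.0 equiv, slow addition), THF, −78 °C, N2, dark
Reagents that add atoms: N-bromosuccinimide, O=C1CCC(=O)N1Br
Why: Electrophilic aromatic bromination, in which the free phloroglucinol ring B is far more nucleophilic than the dibromodimethoxy ring A, its open positions C3' and C5' are equivalent so only one monobromide can form, and one equivalent of reagent at low temperature together with the deactivating first bromine should stop the reaction there.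

Step 8
Reactants: 12 2-bromo-4-[(2,3-dibromo-4,5-dimethoxyphenyl)methyl]benzene-1,3,5-triol
Product: 13 vidalol A (2-bromo-4-[(2,3-dibromo-4,5-dihydroxyphenyl)methyl]benzene-1,3,5-triol)
Conditions: BBr3 (8 equiv), CH2Cl2, −78 °C to rt; then H2O
Reagents that add atoms: none
Why: Lewis acid-mediated aryl methyl ether cleavage, in which BBr3 binds each methoxy oxygen and bromide removes the methyl group by SN2 attack, the excess covering the three free phenols held as borates, and aqueous work-up should release the pentaphenol.

**Compound list**
1 | 5-bromovanillin (3-bromo-4-hydroxy-5-methoxybenzaldehyde) | COc1cc(C=O)cc(Br)c1O | starting material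
2 | 2,3-dibromo-4-hydroxy-5-methoxybenzaldehyde | COc1cc(C=O)c(Br)c(Br)c1O | intermediate
3 | 2,3-dibromo-4,5-dimethoxybenzaldehyde | COc1cc(C=O)c(Br)c(Br)c1OC | intermediate
4 | diethyl malonate | CCOC(=O)CC(=O)OCC | starting material
5 | diethyl 2-[(2,3-dibromo-4,5-dimethoxyphenyl)methylidene]malonate | CCOC(=O)C(=Cc1cc(OC)c(OC)c(Br)c1Br)C(=O)OCC | intermediate
6 | diethyl 2-[(2,3-dibromo-4,5-dimethoxyphenyl)methyl]malonate | CCOC(=O)C(Cc1cc(OC)c(OC)c(Br)c1Br)C(=O)OCC | intermediate
7 | diethyl 3-oxopentanedioate | CCOC(=O)CC(=O)CC(=O)OCC | starting material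
8 | diethyl 2-[(2,3-dibromo-4,5-dimethoxyphenyl)methyl]-4-(ethoxycarbonyl)-3,5-dioxoheptanedioate (tautomer and diastereomer mixture, not isolated) | CCOC(=O)C(Cc1cc(OC)c(OC)c(Br)c1Br)C(=O)C(C(=O)OCC)C(=O)CC(=O)OCC | intermediate
9 | diethyl 5-[(2,3-dibromo-4,5-dimethoxyphenyl)methyl]-2,4,6-trihydroxyisophthalate | CCOC(=O)c1c(O)c(Cc2cc(OC)c(OC)c(Br)c2Br)c(O)c(C(=O)OCC)c1O | intermediate
10 | 5-[(2,3-dibromo-4,5-dimethoxyphenyl)methyl]-2,4,6-trihydroxybenzene-1,3-dicarboxylic acid (not isolated) | OC(=O)c1c(O)c(Cc2cc(OC)c(OC)c(Br)c2Br)c(O)c(C(=O)O)c1O | intermediate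
11 | 2-[(2,3-dibromo-4,5-dimethoxyphenyl)methyl]benzene-1,3,5-triol | COc1cc(Cc2c(O)cc(O)cc2O)c(Br)c(Br)c1OC | intermediate
12 | 2-bromo-4-[(2,3-dibromo-4,5-dimethoxyphenyl)methyl]benzene-1,3,5-triol | COc1cc(Cc2c(O)cc(O)c(Br)c2O)c(Br)c(Br)c1OC | intermediate
13 | vidalol A (2-bromo-4-[(2,3-dibromo-4,5-dihydroxyphenyl)methyl]benzene-1,3,5-triol) | Oc1cc(Cc2c(O)cc(O)c(Br)c2O)c(Br)c(Br)c1O | target

**Step count**
Total steps: 8. Longest linear sequence: 8 steps (1 to 13); compounds 4 and 7 enter as purchased.

**Steps most likely to fail**

Step 5. Self-condensation of the oxoglutarate may outrun acylation of the hindered, partly enolised monosubstituted malonate, or the ring may close on oxygen and stall. The fallback sets out from 6 and builds the two bonds one after the other. One ester of 6 would be saponified with one equivalent of KOH in EtOH to the half ester 3-ethoxy-2-[(2,3-dibromo-4,5-dimethoxyphenyl)methyl]-3-oxopropanoic acid F1. SOCl2 would convert this into the acid chloride ethyl 3-chloro-2-[(2,3-dibromo-4,5-dimethoxyphenyl)methyl]-3-oxopropanoate F2. C-acylation of the magnesium chelate of 7 (MgCl2, Et3N, MeCN) with F2 would give the open-chain triester 8 as an isolated compound. A separate Dieckmann closure of 8 with NaOEt in EtOH would rejoin the route at 9.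

Step 7. A second bromination at the remaining ring B position may compete with the first and give mixtures of unbrominated, mono- and dibrominated material. The fallback sets out from 9 and uses one ester as a blocking group. Saponification with one equivalent of KOH would give the half acid 3-[(2,3-dibromo-4,5-dimethoxyphenyl)methyl]-5-(ethoxycarbonyl)-2,4,6-trihydroxybenzoic acid F3. F3 would lose CO2 on acidification and warming to give the monoester ethyl 3-[(2,3-dibromo-4,5-dimethoxyphenyl)methyl]-2,4,6-trihydroxybenzoate F4. F4 has a single open ring B carbon, so NBS can only give ethyl 3-bromo-5-[(2,3-dibromo-4,5-dimethoxyphenyl)methyl]-2,4,6-trihydroxybenzoate F5. Hydrolysis of F5 with KOH to 3-bromo-5-[(2,3-dibromo-4,5-dimethoxyphenyl)methyl]-2,4,6-trihydroxybenzoic acid F6 and decarboxylation on acidification would rejoin the route at 12.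

Step 8. HBr formed during ether cleavage may cause loss or migration of the ring B bromine, since the bromophloroglucinol ring is easily protonated. The fallback sets out from 11 and reverses the last two operations. BBr3 in CH2Cl2 would first cleave the methyl ethers while ring B carries no bromine, giving 2-[(2,3-dibromo-4,5-dihydroxyphenyl)methyl]benzene-1,3,5-triol F7. One equivalent of NBS at −78 °C would then brominate the phloroglucinol ring, which is far more nucleophilic than the dibromocatechol ring, and arrive directly at 13.

**Further compounds**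
F1 | step 5 | 3-ethoxy-2-[(2,3-dibromo-4,5-dimethoxyphenyl)methyl]-3-oxopropanoic acid (racemic) | CCOC(=O)C(Cc1cc(OC)c(OC)c(Br)c1Br)C(=O)O
F2 | step 5 | ethyl 3-chloro-2-[(2,3-dibromo-4,5-dimethoxyphenyl)methyl]-3-oxopropanoate (racemic) | CCOC(=O)C(Cc1cc(OC)c(OC)c(Br)c1Br)C(=O)Cl
F3 | step 7 | 3-[(2,3-dibromo-4,5-dimethoxyphenyl)methyl]-5-(ethoxycarbonyl)-2,4,6-trihydroxybenzoic acid | OC(=O)c1c(O)c(Cc2cc(OC)c(OC)c(Br)c2Br)c(O)c(C(=O)OCC)c1O
F4 | step 7 | ethyl 3-[(2,3-dibromo-4,5-dimethoxyphenyl)methyl]-2,4,6-trihydroxybenzoate | CCOC(=O)c1c(O)cc(O)c(Cc2cc(OC)c(OC)c(Br)c2Br)c1O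
F5 | step 7 | ethyl 3-bromo-5-[(2,3-dibromo-4,5-dimethoxyphenyl)methyl]-2,4,6-trihydroxybenzoate | CCOC(=O)c1c(O)c(Br)c(O)c(Cc2cc(OC)c(OC)c(Br)c2Br)c1O
F6 | step 7 | 3-bromo-5-[(2,3-dibromo-4,5-dimethoxyphenyl)methyl]-2,4,6-trihydroxybenzoic acid | OC(=O)c1c(O)c(Br)c(O)c(Cc2cc(OC)c(OC)c(Br)c2Br)c1O
F7 | step 8 | 2-[(2,3-dibromo-4,5-dihydroxyphenyl)methyl]benzene-1,3,5-triol | Oc1cc(Cc2c(O)cc(O)cc2O)c(Br)c(Br)c1O
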